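## Analysis of the target

Target 17, (1R,2S)-1-(6-carboxy-2-oxo-2H-pyran-4-yl)-6,7-dihydroxy-1,2-dihydronaphthalene-2,3-dicarboxylic acid, is a 1,2-dihydronaphthalene. Ring A is the catechol-bearing benzo ring; ring B holds the sp3 carbons C1 and C2 and the C3=C4 double bond, conjugated with ring A and with the C3 carboxyl group. C1 carries a 2-pyranone bound through C4′ with a carboxyl group on C6′, and C2 carries the third carboxyl group. The two stereocentres are neighbours and trans. Trans is the more stable relation, because both groups can then sit pseudoaxial, clear of the C8 peri hydrogen and of the C3 carboxyl. It is not the relation that a proton delivered to C2 from the open face (away from the pyranone) would give. Sensitive points are the pyranone (an enol lactone and Michael acceptor that nucleophilic bases open), C1–H (benzylic and γ to the lactone carbonyl, hence base-labile), C2–H (α to a carboxyl and allylic), the oxidisable catechol, and the tendency of the dihydronaphthalene to aromatise or shift its double bond. The difficulty is to assemble ring B with three acid-level carbons and a heterocycle on a stereogenic benzylic carbon without exposing C1 to base. The strategy rests on one feature: C2 and C3 are both α-carbons of carboxyl groups, so ring B contains a succinate unit whose C2–C3 bond joins two carbons of like polarity, and C4 links C3 to C4a, the ring A carbon para to the C7 oxygen. A bond between two such α-carbons is best made by a radical, a bond to a carbon para to oxygen by a cation, and one oxidative event can supply both.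

## Retrosynthetic reasoning

Target 17 is traced to the fully methylated trans triester 15, by way of catechol 16. The bonds cut are the five O–CH3 bonds (two aryl ethers, three esters). Keeping every acid and both phenols methylated until the end protects the catechol through the oxidative and Lewis acidic steps. The forward unmasking has to be done with acid alone, under which neither C1 nor C2 can enolise.

Triester 15 is traced to its C2 epimer mixture 14, and 14 to the geminal triester 13, by restoring a second ester on C2. C2 has to be a malonate carbon for the ring-forming step, so one carboxyl must later be removed and the C2 configuration set afterwards. A kinetic protonation cannot be trusted for this, because a proton arriving anti to the C1 pyranone would leave the ester cis. The forward sequence therefore removes the extra ester at the ester stage and then equilibrates C2 to the trans isomer, before the acid-only unmasking freezes it.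

Triester 13 is traced to the 4-methoxytetralin 12 by adding the elements of an alcohol across C3=C4. The methoxy group at C4 is the leaving group that the ring closure itself installs. Its acid-induced loss has to bring both C3/C4 diastereomers to the same alkene.

Tetralin 12 is cut at C2–C3 and at C4–C4a, giving malonate 9 and methyl (E)-3-methoxyacrylate 10. This is the key disconnection. Other cuts of ring B would form a bond at the base-labile C1 or would need the pyranone as a nucleophile, whereas this pair leaves C1 as a spectator set earlier. C2–C3 unites two carboxyl α-carbons and so calls for a radical from the malonate. C4–C4a is then closed by the cation that the same oxidation produces next to the methoxy group. The gain is ring B with all three of its carboxyl carbons at the right oxidation level, in an acidic medium.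

Malonate 9 is cut at the bond between the benzylic carbon and the aryl ring, giving alkylidene malonate 7 and 3,4-dimethoxyphenylboronic acid 8. The aryl group is the partner chosen as nucleophile because 8 is commercial and no pyranonyl organometallic is needed. The forward reaction, a catalytic asymmetric conjugate arylation, has to set the one stereocentre that is carried through the whole route.

Alkylidene malonate 7 is cut at its C=C bond into aldehyde 5 and dimethyl malonate 6, a condensation that needs only a non-nucleophilic promoter.

Aldehyde 5 is traced to methylpyranone 4 by adjusting the oxidation level of the 4-methyl group, the carbon that ends as C1 of 17. Pyranone 4 is cut at the lactone C–O bond and at the C5′–C6′ bond, through keto diester 3, to methyl 3-methylbut-2-enoate 1 and dimethyl oxalate 2. The pyranone with its C6′ carboxyl is thus built in one operation from two bulk esters.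

## Alternatives that were turned down

Alternative 1: The pyranone is traced back to a pendant catechol, dimethyl (1R,2S)-1-(3,4-dihydroxyphenyl)-6,7-dimethoxy-1,2-dihydronaphthalene-2,3-dicarboxylate A1.
- Forward key step: a non-heme iron extradiol dioxygenase cuts A1 with O2 between C4″ and C5″, the ring-opened semialdehyde closes to a cyclic hemiacetal, and a dehydrogenase oxidises it to the pyranone acid A2 (O1′–C2′ bond).
- For: it follows the likely biogenesis and brings in the base-sensitive pyranone last. A1 belongs to the aryldihydronaphthalene lignans, whose trans C1/C2 relation is set as ring B forms. On control of C2 this alternative is stronger than the chosen route, which has to equilibrate C2 afterwards.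
- Against: the enzyme must accept a bulky 4-substituted catechol and cut only at C4″–C5″. A cut at C2″–C3″ would attach ring B to C3′, and a cut between the hydroxyls gives no pyranone. The semialdehyde is reactive, two proteins and a cofactor are needed, and no dependable chemical surrogate exists. Ring A must still be carried as its dimethyl ether and cleaved at the end, and A1 needs its own asymmetric synthesis.
- Comparison: the chosen route offers, in place of the late pyranone, a pyranone made in two steps from bulk esters and a risk step that is a chemical C–C bond formation of a known type, open to ordinary optimisation.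

Alternative 2: The pyranone is cut at O1′–C6′ and C4′–C5′ into the alkynoic acid 3-[(1R,2S)-6,7-dimethoxy-2,3-bis(methoxycarbonyl)-1,2-dihydronaphthalen-1-yl]prop-2-ynoic acid A3 and 3,3-diethoxyprop-1-yne A4.
- Forward key step: [(Ph3P)Au]OTf, made from Ph3PAuCl and AgOTf, adds the acid of A3 across the terminal alkyne of A4 and then closes the enol ester 6-endo-dig onto the activated ynoate, giving the 6′-(diethoxymethyl)pyranone A5.
- For: it is convergent, catalytic and nearly neutral, and the pyranone substitution pattern is unambiguous. The heterocycle is formed on a finished ring B, so on late introduction of the pyranone it is stronger than the chosen route.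
- Against: A3 has a benzylic, propargylic C1–H that can isomerise to an allene. The electron-rich ring A and the C2 ester carbonyl are internal nucleophiles for the gold-activated alkyne, and propiolic acids can lose CO2 under coinage-metal catalysis. A5 has C6′ at the aldehyde level, so two further redox steps follow. Making trans, enantiopure A3 is the ring B problem of the target over again.
- Comparison: the chosen route has every carboxyl carbon at its final oxidation level from the start and solves ring B and the C1–pyranone link together.

Alternative 3: Ring B is cut at C1–C8a and C4–C4a into the cyclobutanone methyl 4-[(1R,2R)-2-(methoxycarbonyl)-4-oxocyclobutyl]-2-oxo-2H-pyran-6-carboxylate A6 and 4,5-dimethoxybenzyne A8.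
- Forward key step: CsF generates A8 from 4,5-dimethoxy-2-(trimethylsilyl)phenyl triflate A7, and the aryne inserts into the acyl–alkyl bond of A6, giving the trans tetralone A9.
- For: two aryl–carbon bonds and ring B form in one strain-driven step. The aryne is symmetric, so there is no regiochemical question on ring A. On that point it is stronger than the chosen route, which relies on para direction.
- Against: the insertion starts from the enolate at the pyranone-bearing carbon and ends, after fragmentation, with a carbanion at the same carbon, so C1 is planar twice under basic fluoride conditions and is re-formed by protonation. A ketone activated only by a vinylogous acceptor lies outside the usual 1,3-dicarbonyl substrates and can stop at α-arylation. A9 lacks the C3 carboxyl and has a C4 ketone, so acylation, reduction and dehydration must follow. Enantioenriched A6 is a demanding target in itself.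
- Comparison: the chosen annulation installs the C3 carboxyl and a C4 leaving group in the ring-forming step itself and never makes C1 planar while ring B is built.

Key step: step 5

Assumption: in step 4 the enantiomer of the diene ligand that gives (S)-9 is used; which of the two it is follows from a first run with either antipode.

Step 1
Reactants: 1 methyl 3-methylbut-2-enoate; 2 dimethyl oxalate
Product: 4 methyl 4-methyl-2-oxo-2H-pyran-6-carboxylate, via dimethyl 3-methyl-5-oxohex-2-enedioate 3 (not isolated)
Conditions: KOMe, MeOH/Et2O, 0 °C → rt; AcOH; then TsOH·H2O (cat.), PhMe, reflux (−MeOH)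
Reagents that add atoms: none
Why: Vinylogous Claisen condensation: the γ-dienolate of 1 is acylated by 2 at a methyl carbon and the product is held as the stabilised potassium enolate of 3; acid then closes the enol oxygen of the 2-oxo ester onto the enoate carbonyl (enol lactonisation), the enoate geometry being mobile through the conjugated dienol, and no stereocentre is formed.

Step 2
Reactants: 4 methyl 4-methyl-2-oxo-2H-pyran-6-carboxylate
Product: 5 methyl 4-formyl-2-oxo-2H-pyran-6-carboxylate
Conditions: SeO2, 1,4-dioxane, reflux
Reagents that add atoms: selenium dioxide, O=[Se]=O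
Why: Riley oxidation of a methyl group on the β-carbon of an unsaturated lactone, the reaction that converts 4-methylcoumarins into 4-formylcoumarins; this vinylogous methyl is the only enolisable position of 4.

Step 3
Reactants: 5 methyl 4-formyl-2-oxo-2H-pyran-6-carboxylate; 6 dimethyl malonate
Product: 7 dimethyl 2-{[6-(methoxycarbonyl)-2-oxo-2H-pyran-4-yl]methylidene}propanedioate
Conditions: TiCl4, pyridine, THF, 0 °C → rt
Reagents that add atoms: none
Why: Knoevenagel condensation under Lewis acid/weak base conditions, chosen because nucleophilic secondary amines would open the pyranone; the electron-poor aldehyde condenses readily and, the two esters being alike, no alkene geometry arises.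

Step 4
Reactants: 7 dimethyl 2-{[6-(methoxycarbonyl)-2-oxo-2H-pyran-4-yl]methylidene}propanedioate; 8 3,4-dimethoxyphenylboronic acid
Product: 9 dimethyl 2-[(S)-(3,4-dimethoxyphenyl)[6-(methoxycarbonyl)-2-oxo-2H-pyran-4-yl]methyl]propanedioate
Conditions: [RhCl(C2H4)2]2 (cat.), 2,5-diphenylbicyclo[2.2.2]octa-2,5-diene (single enantiomer, cat.), KOH (cat.), dioxane/H2O, 30 °C
Reagents that add atoms: none
Why: Rhodium-catalysed asymmetric conjugate arylation (Hayashi–Miyaura reaction): the monovalent aryl–rhodium species Ar–Rh(diene) formed by transmetalation inserts the doubly activated alkene at the exocyclic carbon and water protonates the malonate enolate; the C2-symmetric diene tells the alkene faces apart by the pyranonyl versus hydrogen substituent and so sets the benzylic centre, while the acidic malonate C–H of 9 takes up any base before C1–H can.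

Step 5
Reactants: 9 dimethyl 2-[(S)-(3,4-dimethoxyphenyl)[6-(methoxycarbonyl)-2-oxo-2H-pyran-4-yl]methyl]propanedioate; 10 methyl (E)-3-methoxyacrylate
Product: 12 trimethyl (1R)-4,6,7-trimethoxy-1-[6-(methoxycarbonyl)-2-oxo-2H-pyran-4-yl]-3,4-dihydronaphthalene-2,2,3(1H)-tricarboxylate (C3/C4 epimers), via open-chain oxocarbenium ion 11 (not isolated)
Conditions: Mn(OAc)3·2H2O (2.5 equiv), Cu(OAc)2·H2O (0.2 equiv), 10 (4 equiv), AcOH/Ac2O, 70 °C, Ar
Reagents that add atoms: none
Why: Mn(OAc)3 binds the malonate of 9 as its enolate on trivalent manganese and oxidises it to the electrophilic tertiary C2 radical, which has no intramolecular outlet (attack on either ring would make a four-membered ring) and adds to the ester-bearing carbon of the push–pull alkene 10, the nucleophilic end of its enol ether (C2–C3 bond). The resulting methoxy-stabilised C4 radical is oxidised by divalent copper, which Mn(OAc)3 regenerates, to oxocarbenium ion 11. Ion 11 alkylates ring A at the carbon para to the C7 methoxy group (C4–C4a bond) in a six-membered Friedel–Crafts closure, 6-exo with respect to the C=O+ bond; an acetate adduct of 11, should it form, re-ionises in the hot acid or in step 6. The closest known reaction type is the manganese triacetate-mediated oxidative annulation of benzylmalonates with alkenes to tetralins, run here with a β-alkoxyacrylate so that the ring closes through a cation. C3 and C4 arise without control and both become sp2 in step 6, C2 bears two identical esters and is not stereogenic, and C1 is untouched because the medium is acidic throughout. Two selectivities are required: addition at the α-carbon of 10, which rests on polarity matching and on alkoxy stabilisation of the adduct radical, and closure at C4a instead of the carbon flanked by the tether and a methoxy group, which rests on para activation and on the crowding of the other ortho site.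

Step 6
Reactants: 12 trimethyl (1R)-4,6,7-trimethoxy-1-[6-(methoxycarbonyl)-2-oxo-2H-pyran-4-yl]-3,4-dihydronaphthalene-2,2,3(1H)-tricarboxylate
Product: 13 trimethyl (1R)-6,7-dimethoxy-1-[6-(methoxycarbonyl)-2-oxo-2H-pyran-4-yl]naphthalene-2,2,3(1H)-tricarboxylate
Conditions: TsOH·H2O (cat.), PhMe, 100 °C
Reagents that add atoms: none
Why: Acid-induced E1 elimination: the C4 methoxy group leaves as a benzylic cation stabilised by the para C7 methoxy group and the C3 proton, α to the ester, is lost, so all C3/C4 diastereomers converge on the conjugated alkene; C1 does not enolise under acid.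

Step 7
Reactants: 13 trimethyl (1R)-6,7-dimethoxy-1-[6-(methoxycarbonyl)-2-oxo-2H-pyran-4-yl]naphthalene-2,2,3(1H)-tricarboxylate
Product: 14 dimethyl (1R)-6,7-dimethoxy-1-[6-(methoxycarbonyl)-2-oxo-2H-pyran-4-yl]-1,2-dihydronaphthalene-2,3-dicarboxylate (C2 epimers)
Conditions: LiCl, H2O, AcOH (1 equiv), DMSO, 120 °C
Reagents that add atoms: none
Why: Krapcho dealkoxycarbonylation: chloride demethylates one of the geminal, allylic malonate esters, the carboxylate loses CO2 through a dienolate stabilised by the C3=C4 alkene, and α-protonation restores the styrene; the new C2 centre is not relied on here, since proton delivery anti to the C1 pyranone favours the cis ester, and the AcOH buffer keeps the medium from turning basic toward C1.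

Step 8
Reactants: 14 dimethyl (1R)-6,7-dimethoxy-1-[6-(methoxycarbonyl)-2-oxo-2H-pyran-4-yl]-1,2-dihydronaphthalene-2,3-dicarboxylate (C2 epimers)
Product: 15 dimethyl (1R,2S)-6,7-dimethoxy-1-[6-(methoxycarbonyl)-2-oxo-2H-pyran-4-yl]-1,2-dihydronaphthalene-2,3-dicarboxylate
Conditions: DBU (cat.), PhMe, rt, Ar
Reagents that add atoms: none
Why: Base-mediated epimerisation of an ester α-centre under thermodynamic control: C2 settles trans to the C1 pyranone because only the trans isomer can hold both groups pseudoaxial, clear of the C8 peri hydrogen and of the C3 ester; the cis isomer has a pseudoaxial C2–H aligned with the C3=C4 π-system and is the one deprotonated, whereas in the trans isomer C1–H and C2–H both lie near the ring plane, which should spare C1.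

Step 9
Reactants: 15 dimethyl (1R,2S)-6,7-dimethoxy-1-[6-(methoxycarbonyl)-2-oxo-2H-pyran-4-yl]-1,2-dihydronaphthalene-2,3-dicarboxylate
Product: 17 (1R,2S)-1-(6-carboxy-2-oxo-2H-pyran-4-yl)-6,7-dihydroxy-1,2-dihydronaphthalene-2,3-dicarboxylic acid, via catechol triester 16 (not isolated)
Conditions: BBr3, CH2Cl2, −78 → 0 °C; then 3 M HCl, dioxane, 80 °C, Ar
Reagents that add atoms: water, O
Why: Lewis acid cleavage of the two aryl methyl ethers followed by acid-catalysed hydrolysis of the three methyl esters; 2-pyranone-6-carboxylic acids are themselves formed in hot mineral acid and survive it, and neither C1 nor C2 enolises under acid, so the configuration from steps 4 and 8 is carried into the target.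

Compound list

1 | methyl 3-methylbut-2-enoate | COC(=O)C=C(C)C | starting material
2 | dimethyl oxalate | COC(=O)C(=O)OC | starting material
3 | dimethyl 3-methyl-5-oxohex-2-enedioate (as potassium enolate, alkene geometry mobile) | COC(=O)C(=O)CC(C)=CC(=O)OC | intermediate (not isolated)
4 | methyl 4-methyl-2-oxo-2H-pyran-6-carboxylate | Cc1cc(C(=O)OC)oc(=O)c1 | intermediate
5 | methyl 4-formyl-2-oxo-2H-pyran-6-carboxylate | O=Cc1cc(C(=O)OC)oc(=O)c1 | intermediate
6 | dimethyl malonate | COC(=O)CC(=O)OC | starting material
7 | dimethyl 2-{[6-(methoxycarbonyl)-2-oxo-2H-pyran-4-yl]methylidene}propanedioate | COC(=O)C(=Cc1cc(C(=O)OC)oc(=O)c1)C(=O)OC | intermediate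
8 | 3,4-dimethoxyphenylboronic acid | COc1ccc(B(O)O)cc1OC | starting material
9 | dimethyl 2-[(S)-(3,4-dimethoxyphenyl)[6-(methoxycarbonyl)-2-oxo-2H-pyran-4-yl]methyl]propanedioate | COC(=O)C(C(=O)OC)[C@@H](c1ccc(OC)c(OC)c1)c1cc(C(=O)OC)oc(=O)c1 | intermediate
10 | methyl (E)-3-methoxyacrylate | CO/C=C/C(=O)OC | starting material
11 | open-chain O-methyl oxocarbenium ion at C4 (adduct of 9 and 10 after two one-electron oxidations) | COC(=O)C(C=[O+]C)C(C(=O)OC)(C(=O)OC)[C@@H](c1ccc(OC)c(OC)c1)c1cc(C(=O)OC)oc(=O)c1 | intermediate (not isolated)
12 | trimethyl (1R)-4,6,7-trimethoxy-1-[6-(methoxycarbonyl)-2-oxo-2H-pyran-4-yl]-3,4-dihydronaphthalene-2,2,3(1H)-tricarboxylate (C3/C4 epimers) | COC(=O)C1C(OC)c2cc(OC)c(OC)cc2[C@@H](c2cc(C(=O)OC)oc(=O)c2)C1(C(=O)OC)C(=O)OC | intermediate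
13 | trimethyl (1R)-6,7-dimethoxy-1-[6-(methoxycarbonyl)-2-oxo-2H-pyran-4-yl]naphthalene-2,2,3(1H)-tricarboxylate | COC(=O)C1=Cc2cc(OC)c(OC)cc2[C@@H](c2cc(C(=O)OC)oc(=O)c2)C1(C(=O)OC)C(=O)OC | intermediate
14 | dimethyl (1R)-6,7-dimethoxy-1-[6-(methoxycarbonyl)-2-oxo-2H-pyran-4-yl]-1,2-dihydronaphthalene-2,3-dicarboxylate (C2 epimers) | COC(=O)C1=Cc2cc(OC)c(OC)cc2[C@@H](c2cc(C(=O)OC)oc(=O)c2)C1C(=O)OC | intermediate
15 | dimethyl (1R,2S)-6,7-dimethoxy-1-[6-(methoxycarbonyl)-2-oxo-2H-pyran-4-yl]-1,2-dihydronaphthalene-2,3-dicarboxylate | COC(=O)C1=Cc2cc(OC)c(OC)cc2[C@@H](c2cc(C(=O)OC)oc(=O)c2)[C@@H]1C(=O)OC | intermediate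
16 | dimethyl (1R,2S)-6,7-dihydroxy-1-[6-(methoxycarbonyl)-2-oxo-2H-pyran-4-yl]-1,2-dihydronaphthalene-2,3-dicarboxylate | COC(=O)C1=Cc2cc(O)c(O)cc2[C@@H](c2cc(C(=O)OC)oc(=O)c2)[C@@H]1C(=O)OC | intermediate (not isolated)
17 | (1R,2S)-1-(6-carboxy-2-oxo-2H-pyran-4-yl)-6,7-dihydroxy-1,2-dihydronaphthalene-2,3-dicarboxylic acid | O=C(O)C1=Cc2cc(O)c(O)cc2[C@@H](c2cc(C(=O)O)oc(=O)c2)[C@@H]1C(=O)O | target

Total step count: 9. Longest linear sequence: 9 steps (1 to 17); 6, 8 and 10 enter as purchased reagents.

Steps least certain to work

Step 5 (key step). The hindered tertiary malonyl radical may add too slowly to a 1,2-disubstituted alkene, so that oxidation of the malonate to its α-acetoxy derivative or hydrogen abstraction takes over. Addition may also go to the methoxy-bearing carbon of 10, which would place the ester at C4. Slow closure of 11 is the least serious failure, since its acetate adduct can still be ionised in step 6. Fallback, from 9 to 13: the same oxidant pair is used with vinyl acetate in place of 10, so that the radical can only add to an unsubstituted terminus. Closure gives dimethyl (1R)-4-acetoxy-6,7-dimethoxy-1-[6-(methoxycarbonyl)-2-oxo-2H-pyran-4-yl]-3,4-dihydronaphthalene-2,2(1H)-dicarboxylate F1. TsOH in toluene eliminates acetic acid to dimethyl (1R)-6,7-dimethoxy-1-[6-(methoxycarbonyl)-2-oxo-2H-pyran-4-yl]naphthalene-2,2(1H)-dicarboxylate F2. Vilsmeier–Haack formylation (POCl3, DMF) of this electron-rich styrene at C3 gives dimethyl (1R)-3-formyl-6,7-dimethoxy-1-[6-(methoxycarbonyl)-2-oxo-2H-pyran-4-yl]naphthalene-2,2(1H)-dicarboxylate F3. Pinnick oxidation (NaClO2, NaH2PO4, 2-methylbut-2-ene) gives (4R)-6,7-dimethoxy-3,3-bis(methoxycarbonyl)-4-[6-(methoxycarbonyl)-2-oxo-2H-pyran-4-yl]-3,4-dihydronaphthalene-2-carboxylic acid F4, and trimethylsilyldiazomethane in MeOH/PhMe returns the route at 13. The C3 carboxyl carbon is thus introduced by electrophilic formylation after the ring is closed, instead of with the alkene partner.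

Step 4. Enantioface discrimination may be poor because the two geminal esters are alike and only the β-substituent distinguishes the faces. Protodeboronation of the electron-rich 8 and hydroxide attack on the pyranone may also compete. Fallback, from 5 to 9: 5 is condensed with methyl cyanoacetate (TiCl4, pyridine) to methyl (2E)-2-cyano-3-[6-(methoxycarbonyl)-2-oxo-2H-pyran-4-yl]prop-2-enoate F5, a geometrically defined arylmethylene cyanoacetate, the acceptor class for which this diene-based arylation is established. Arylation with 8 under the step 4 catalyst gives methyl (3S)-2-cyano-3-(3,4-dimethoxyphenyl)-3-[6-(methoxycarbonyl)-2-oxo-2H-pyran-4-yl]propanoate F6 as C2 epimers. A Pinner reaction (HCl, MeOH, 0 °C → rt; then H2O) turns the nitrile into the second methyl ester under acid and returns the route at 9.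

Step 7. Chloride may also demethylate the pyranone ester or the C3 ester, the pyranone may open in hot wet DMSO, and C1 may lose integrity if the buffer is exhausted and the medium turns basic. Fallback, from 13 to 14: all four esters are hydrolysed with aqueous HCl in dioxane at 90 °C, the aryl ethers staying intact. The resulting (1R)-1-(6-carboxy-2-oxo-2H-pyran-4-yl)-6,7-dimethoxynaphthalene-2,2,3(1H)-tricarboxylic acid F7 loses CO2 from its C2 malonic acid in the same hot acid and gives (1R)-1-(6-carboxy-2-oxo-2H-pyran-4-yl)-6,7-dimethoxy-1,2-dihydronaphthalene-2,3-dicarboxylic acid F8 as C2 epimers. Trimethylsilyldiazomethane re-forms the three methyl esters and returns the route at 14. This replaces nucleophilic dealkylation by acid hydrolysis and thermal decarboxylation.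

Step 8. The base may also remove the γ-proton of the pyranone at C1 and erode the enantiomeric purity, the dienolate may be protonated at C4 so that the double bond moves to C2=C3, and traces of air may oxidise the dienolate to the naphthalene. Fallback, from 14 to 17: the base step is dropped and the C2 mixture 14 is taken through the conditions of step 9. The cis components pass through dimethyl (1R,2R)-6,7-dihydroxy-1-[6-(methoxycarbonyl)-2-oxo-2H-pyran-4-yl]-1,2-dihydronaphthalene-2,3-dicarboxylate F9 to (1R,2R)-1-(6-carboxy-2-oxo-2H-pyran-4-yl)-6,7-dihydroxy-1,2-dihydronaphthalene-2,3-dicarboxylic acid F10. F10 is removed from 17 by preparative reversed-phase chromatography. Equilibration is replaced by separation and C1 sees only acid, at the price of losing the cis material.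

Step 2. Oxidation may run on to the carboxylic acid, or stall and leave the electron-poor pyranone to decompose at the temperature needed. Fallback, from 4 to 5: Wohl–Ziegler bromination (NBS, AIBN, PhCF3, 80 °C) gives methyl 4-(bromomethyl)-2-oxo-2H-pyran-6-carboxylate F11, and a Kornblum-type oxidation of the bromide with N-methylmorpholine N-oxide (MeCN, rt) returns the route at 5.

Further compounds

F1 | step 5 | dimethyl (1R)-4-acetoxy-6,7-dimethoxy-1-[6-(methoxycarbonyl)-2-oxo-2H-pyran-4-yl]-3,4-dihydronaphthalene-2,2(1H)-dicarboxylate (C4 epimers) | C1C(OC(C)=O)c2cc(OC)c(OC)cc2[C@@H](c2cc(C(=O)OC)oc(=O)c2)C1(C(=O)OC)C(=O)OC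
F2 | step 5 | dimethyl (1R)-6,7-dimethoxy-1-[6-(methoxycarbonyl)-2-oxo-2H-pyran-4-yl]naphthalene-2,2(1H)-dicarboxylate | C1=Cc2cc(OC)c(OC)cc2[C@@H](c2cc(C(=O)OC)oc(=O)c2)C1(C(=O)OC)C(=O)OC
F3 | step 5 | dimethyl (1R)-3-formyl-6,7-dimethoxy-1-[6-(methoxycarbonyl)-2-oxo-2H-pyran-4-yl]naphthalene-2,2(1H)-dicarboxylate | O=CC1=Cc2cc(OC)c(OC)cc2[C@@H](c2cc(C(=O)OC)oc(=O)c2)C1(C(=O)OC)C(=O)OC
F4 | step 5 | (4R)-6,7-dimethoxy-3,3-bis(methoxycarbonyl)-4-[6-(methoxycarbonyl)-2-oxo-2H-pyran-4-yl]-3,4-dihydronaphthalene-2-carboxylic acid | O=C(O)C1=Cc2cc(OC)c(OC)cc2[C@@H](c2cc(C(=O)OC)oc(=O)c2)C1(C(=O)OC)C(=O)OC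
F5 | step 4 | methyl (2E)-2-cyano-3-[6-(methoxycarbonyl)-2-oxo-2H-pyran-4-yl]prop-2-enoate | COC(=O)/C(C#N)=C/c1cc(C(=O)OC)oc(=O)c1
F6 | step 4 | methyl (3S)-2-cyano-3-(3,4-dimethoxyphenyl)-3-[6-(methoxycarbonyl)-2-oxo-2H-pyran-4-yl]propanoate (C2 epimers) | COC(=O)C(C#N)[C@@H](c1ccc(OC)c(OC)c1)c1cc(C(=O)OC)oc(=O)c1
F7 | step 7 | (1R)-1-(6-carboxy-2-oxo-2H-pyran-4-yl)-6,7-dimethoxynaphthalene-2,2,3(1H)-tricarboxylic acid | O=C(O)C1=Cc2cc(OC)c(OC)cc2[C@@H](c2cc(C(=O)O)oc(=O)c2)C1(C(=O)O)C(=O)O
F8 | step 7 | (1R)-1-(6-carboxy-2-oxo-2H-pyran-4-yl)-6,7-dimethoxy-1,2-dihydronaphthalene-2,3-dicarboxylic acid (C2 epimers) | O=C(O)C1=Cc2cc(OC)c(OC)cc2[C@@H](c2cc(C(=O)O)oc(=O)c2)C1C(=O)O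
F9 | step 8 | dimethyl (1R,2R)-6,7-dihydroxy-1-[6-(methoxycarbonyl)-2-oxo-2H-pyran-4-yl]-1,2-dihydronaphthalene-2,3-dicarboxylate | COC(=O)C1=Cc2cc(O)c(O)cc2[C@@H](c2cc(C(=O)OC)oc(=O)c2)[C@H]1C(=O)OC
F10 | step 8 | (1R,2R)-1-(6-carboxy-2-oxo-2H-pyran-4-yl)-6,7-dihydroxy-1,2-dihydronaphthalene-2,3-dicarboxylic acid | O=C(O)C1=Cc2cc(O)c(O)cc2[C@@H](c2cc(C(=O)O)oc(=O)c2)[C@H]1C(=O)O
F11 | step 2 | methyl 4-(bromomethyl)-2-oxo-2H-pyran-6-carboxylate | BrCc1cc(C(=O)OC)oc(=O)c1
A1 | alternative 1 | dimethyl (1R,2S)-1-(3,4-dihydroxyphenyl)-6,7-dimethoxy-1,2-dihydronaphthalene-2,3-dicarboxylate | COC(=O)C1=Cc2cc(OC)c(OC)cc2[C@@H](c2ccc(O)c(O)c2)[C@@H]1C(=O)OC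
A2 | alternative 1 | 4-[(1R,2S)-6,7-dimethoxy-2,3-bis(methoxycarbonyl)-1,2-dihydronaphthalen-1-yl]-2-oxo-2H-pyran-6-carboxylic acid | COC(=O)C1=Cc2cc(OC)c(OC)cc2[C@@H](c2cc(C(=O)O)oc(=O)c2)[C@@H]1C(=O)OC
A3 | alternative 2 | 3-[(1R,2S)-6,7-dimethoxy-2,3-bis(methoxycarbonyl)-1,2-dihydronaphthalen-1-yl]prop-2-ynoic acid | COC(=O)C1=Cc2cc(OC)c(OC)cc2[C@@H](C#CC(=O)O)[C@@H]1C(=O)OC
A4 | alternative 2 | 3,3-diethoxyprop-1-yne | C#CC(OCC)OCC
A5 | alternative 2 | dimethyl (1R,2S)-1-[6-(diethoxymethyl)-2-oxo-2H-pyran-4-yl]-6,7-dimethoxy-1,2-dihydronaphthalene-2,3-dicarboxylate | COC(=O)C1=Cc2cc(OC)c(OC)cc2[C@@H](c2cc(C(OCC)OCC)oc(=O)c2)[C@@H]1C(=O)OC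
A6 | alternative 3 | methyl 4-[(1R,2R)-2-(methoxycarbonyl)-4-oxocyclobutyl]-2-oxo-2H-pyran-6-carboxylate | O=C1C[C@@H](C(=O)OC)[C@@H]1c1cc(C(=O)OC)oc(=O)c1
A7 | alternative 3 | 4,5-dimethoxy-2-(trimethylsilyl)phenyl trifluoromethanesulfonate | COc1cc(OS(=O)(=O)C(F)(F)F)c([Si](C)(C)C)cc1OC
A8 | alternative 3 | 4,5-dimethoxybenzyne | COC1=CC#CC=C1OC
A9 | alternative 3 | methyl 4-[(1R,2R)-6,7-dimethoxy-2-(methoxycarbonyl)-4-oxo-1,2,3,4-tetrahydronaphthalen-1-yl]-2-oxo-2H-pyran-6-carboxylate | O=C1c2cc(OC)c(OC)cc2[C@@H](c2cc(C(=O)OC)oc(=O)c2)[C@H](C(=O)OC)C1
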